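**Retrosynthetic overview**

1. The target is a (3S)-isoflavan with one stereocentre, C3. C3 is a benzylic CH bonded to C1′ of ring B, to C4 (the CH2 on C4a of ring A) and to C2 (the OCH2 of ring C). C3–C4 is thus a two-carbon unit flanked by both arenes, and it is taken from a vinyl group that receives ring B and ring A in one step.
2. Ring C is the only ring formed. It is closed by O1–C2 Mitsunobu etherification, after C2 has been inserted into the C3–B bond (Matteson) and oxidised to CH2OH.
3. Key disconnection: C3–C1′ and C4–C4a by enantioselective three-component conjunctive coupling of vinylB(pin) 16, ring B aryllithium 17 and ring A triflate 15.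
4. Ring B bromide 9 comes from 2-hydroxy-6-methoxybenzaldehyde (O-prenylation, Claisen, Dakin, silylation, bromination). Its single phenol fixes which catechol oxygen carries the prenyl group.
5. Ring A triflate 15 comes from 2,4-dihydroxybenzaldehyde (TIPS, MOM, Baeyer–Villiger, triflation).

Key step: step 10

Assumption: the enantiomer of the MandyPhos ligand used in step 10 is the one that delivers (S)-19. The sense of induction for this substrate pair is to be assigned on first use (oxidation of a sample to the carbinol, Mosher esters), and the mirror-image ligand is taken if needed.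

Abbreviations: TBS = tert-butyldimethylsilyl, TIPS = triisopropylsilyl, MOM = methoxymethyl, pin = pinacolato. L = 1,1′-bis[bis(4-methoxy-3,5-dimethylphenyl)phosphino]-2,2′-bis[α-(dimethylamino)benzyl]ferrocene (MandyPhos type, single enantiomer).

**Route**

Step 1
Reactants: 1 2-hydroxy-6-methoxybenzaldehyde; 2 prenyl bromide (1-bromo-3-methylbut-2-ene)
Product: 3 2-methoxy-6-[(3-methylbut-2-en-1-yl)oxy]benzaldehyde
Conditions: K2CO3, DMF, rt
Reagents that add atoms: none
Why: Williamson O-alkylation of the only phenol, so the prenyl group sits on the oxygen that becomes O4′ without any regiochemical question.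

Step 2
Reactants: 3 2-methoxy-6-[(3-methylbut-2-en-1-yl)oxy]benzaldehyde
Product: 5 2-hydroxy-6-methoxy-3-(2-methylbut-3-en-2-yl)benzaldehyde, via ortho-dienone 4 (not isolated)
Conditions: PhNEt2, 190 °C, Ar
Reagents that add atoms: none
Why: Aromatic Claisen rearrangement; the [3,3] shift delivers the allyl unit inverted (as 1,1-dimethylallyl) to the only unsubstituted ortho carbon, and enolisation of dienone 4 in the basic solvent restores the arene, the new phenol being held in a hydrogen bond to the aldehyde.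

Step 3
Reactants: 5 2-hydroxy-6-methoxy-3-(2-methylbut-3-en-2-yl)benzaldehyde
Product: 7 3-methoxy-6-(2-methylbut-3-en-2-yl)benzene-1,2-diol, via aryl formate 6 (not isolated)
Conditions: H2O2 (30% aq.), NaOH (aq.), THF, 0 °C → rt, Ar; then dilute HCl, 0 °C
Reagents that add atoms: hydrogen peroxide, OO
Why: Dakin oxidation of an ortho-hydroxybenzaldehyde (hydroperoxide addition, aryl migration, formate hydrolysis) turns the formyl carbon into the second catechol oxygen; alkaline peroxide does not touch the isolated terminal alkene.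

Step 4
Reactants: 7 3-methoxy-6-(2-methylbut-3-en-2-yl)benzene-1,2-diol
Product: 8 2,3-bis[(tert-butyldimethylsilyl)oxy]-1-methoxy-4-(2-methylbut-3-en-2-yl)benzene
Conditions: TBSOTf, 2,6-lutidine, CH2Cl2, 0 °C → rt
Reagents that add atoms: tert-butyldimethylsilyl triflate, CC(C)(C)[Si](C)(C)OS(=O)(=O)C(F)(F)F
Why: Silylation with the silyl triflate is forceful enough to cap both catechol oxygens, including the one beside the quaternary carbon, and gives fluoride-labile groups so that no acid is needed at the end of the route.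

Step 5
Reactants: 8 2,3-bis[(tert-butyldimethylsilyl)oxy]-1-methoxy-4-(2-methylbut-3-en-2-yl)benzene
Product: 9 1-bromo-3,4-bis[(tert-butyldimethylsilyl)oxy]-2-methoxy-5-(2-methylbut-3-en-2-yl)benzene
Conditions: NBS, MeCN, 0 °C → rt, dark
Reagents that add atoms: N-bromosuccinimide, O=C1CCC(=O)N1Br
Why: Electrophilic aromatic bromination; of the two free ring carbons only the future C1′ is ortho to the methoxy group and para to a silyloxy group, the other lies beside the quaternary carbon, and the 1,1-dimethylallyl group has no allylic hydrogen and only a hindered monosubstituted alkene.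

Step 6
Reactants: 10 2,4-dihydroxybenzaldehyde
Product: 11 2-hydroxy-4-[(triisopropylsilyl)oxy]benzaldehyde
Conditions: TIPSCl, imidazole, DMF, 0 °C
Reagents that add atoms: triisopropylsilyl chloride, CC(C)[Si](Cl)(C(C)C)C(C)C
Why: Chemoselective silylation of the 4-hydroxyl, the 2-hydroxyl being tied up in a hydrogen bond to the aldehyde; TIPS is chosen because its aryl ethers tolerate the basic and acidic steps that follow.

Step 7
Reactants: 11 2-hydroxy-4-[(triisopropylsilyl)oxy]benzaldehyde
Product: 12 2-(methoxymethoxy)-4-[(triisopropylsilyl)oxy]benzaldehyde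
Conditions: MOMCl, iPr2NEt, CH2Cl2, 0 → 40 °C
Reagents that add atoms: chloromethyl methyl ether, COCCl
Why: O-alkylation to the MOM acetal gives an ether-type group that cannot migrate to the neighbouring oxygen liberated in step 8 and is later removable without fluoride.

Step 8
Reactants: 12 2-(methoxymethoxy)-4-[(triisopropylsilyl)oxy]benzaldehyde
Product: 14 2-(methoxymethoxy)-4-[(triisopropylsilyl)oxy]phenol, via aryl formate 13 (not isolated)
Conditions: mCPBA, CH2Cl2, 0 °C → rt; then K2CO3 (cat.), MeOH, 0 °C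
Reagents that add atoms: 3-chloroperoxybenzoic acid, OOC(=O)c1cccc(Cl)c1
Why: Baeyer–Villiger (Dakin-type) oxidation; the electron-rich aryl group migrates in the Criegee intermediate to give formate 13, which is cleaved by catalytic methanolysis that leaves the TIPS ether intact.

Step 9
Reactants: 14 2-(methoxymethoxy)-4-[(triisopropylsilyl)oxy]phenol
Product: 15 2-(methoxymethoxy)-4-[(triisopropylsilyl)oxy]phenyl trifluoromethanesulfonate
Conditions: Tf2O, pyridine, CH2Cl2, 0 °C
Reagents that add atoms: trifluoromethanesulfonic anhydride, O=S(=O)(OS(=O)(=O)C(F)(F)F)C(F)(F)F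
Why: O-sulfonylation of the single free phenol gives the halide-free electrophile required by the key step.

Step 10
Reactants: 9 1-bromo-3,4-bis[(tert-butyldimethylsilyl)oxy]-2-methoxy-5-(2-methylbut-3-en-2-yl)benzene; 16 vinylboronic acid pinacol ester; 15 2-(methoxymethoxy)-4-[(triisopropylsilyl)oxy]phenyl trifluoromethanesulfonate
Product: 19 2-[(1S)-1-{3,4-bis[(tert-butyldimethylsilyl)oxy]-2-methoxy-5-(2-methylbut-3-en-2-yl)phenyl}-2-{2-(methoxymethoxy)-4-[(triisopropylsilyl)oxy]phenyl}ethyl]-4,4,5,5-tetramethyl-1,3,2-dioxaborolane, via aryllithium 17 (not isolated), via vinylboronate complex 18 (not isolated)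
Conditions: n-BuLi, THF, −78 °C; 16, −78 °C → rt; volatiles off; then 15, Pd(OAc)2 (2 mol%), L (2.4 mol%), THF, 60 °C
Reagents that add atoms: none
Why: Bromine–lithium exchange gives aryllithium 17, which adds to boron of 16 to form the four-coordinate vinylboronate 18; oxidative addition of triflate 15 to zerovalent palladium gives a cationic divalent arylpalladium species that binds the vinyl group of 18 and induces anti 1,2-migration of the ring B aryl from boron to the internal carbon (C3–C1′) while palladium bonds the terminal carbon, and reductive elimination then forms C4–C4a. The closest known reaction type is the palladium-catalysed enantioselective conjunctive cross-coupling of vinylboron ate complexes with aryl triflates. No ring closes in this step. The single new stereocentre C3 is set by the chiral ferrocenyl bisphosphine on palladium, which selects the enantioface of the bound vinyl group in the metallate shift, and boron stays on C3 as the handle for stereoretentive homologation. The step needs the conjunctive path to win over direct Suzuki-type transmetallation, β-hydride elimination and Heck insertion into the 1,1-dimethylallyl alkene; the wide-bite-angle ligand, the halide-free medium (n-BuLi exchange leaves 1-bromobutane, not a lithium halide, and the electrophile is a triflate) and the far higher π-nucleophilicity of the anionic vinylboronate over the hindered neopentyl-type alkene should secure this. The electron-rich ring B aryl is a good migrating group, and the MOM and silyl ethers are inert under these neutral conditions.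

Step 11
Reactants: 19 the (1S)-boronic ester from step 10; 20 bromochloromethane
Product: 22 2-[(2S)-2-{3,4-bis[(tert-butyldimethylsilyl)oxy]-2-methoxy-5-(2-methylbut-3-en-2-yl)phenyl}-3-{2-(methoxymethoxy)-4-[(triisopropylsilyl)oxy]phenyl}propyl]-4,4,5,5-tetramethyl-1,3,2-dioxaborolane, via chloromethyl boronate complex 21 (not isolated)
Conditions: n-BuLi, THF, −78 °C → rt
Reagents that add atoms: none
Why: Matteson homologation; LiCH2Cl formed in situ by bromine–lithium exchange adds to boron, and the 1,2-shift of the benzylic carbon with loss of chloride proceeds with retention at the migrating carbon, so C3 keeps its configuration while C2 is inserted.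

Step 12
Reactants: 22 the homologated primary boronic ester
Product: 23 (2S)-2-{3,4-bis[(tert-butyldimethylsilyl)oxy]-2-methoxy-5-(2-methylbut-3-en-2-yl)phenyl}-3-{2-(methoxymethoxy)-4-[(triisopropylsilyl)oxy]phenyl}propan-1-ol
Conditions: H2O2 (30% aq.), pH 7 phosphate buffer, THF, 0 °C → rt
Reagents that add atoms: hydrogen peroxide, OO
Why: Oxidation of the primary C–B bond (boron-to-oxygen 1,2-shift) gives the alcohol; the neutral buffer spares the aryl silyl ethers and peroxide does not attack the isolated alkene.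

Step 13
Reactants: 23 the (2S)-propanol from step 12
Product: 24 2-[(2S)-2-{3,4-bis[(tert-butyldimethylsilyl)oxy]-2-methoxy-5-(2-methylbut-3-en-2-yl)phenyl}-3-hydroxypropyl]-5-[(triisopropylsilyl)oxy]phenol
Conditions: HCl (cat., conc. aq.), MeOH, rt
Reagents that add atoms: none
Why: Acid-catalysed transacetalisation of the aryl MOM ether to methanol frees the ring A phenol; the TIPS aryl ether and the two TBS aryl ethers, each flanked on both sides, should resist dilute methanolic acid, and no phenol is yet free beside the 1,1-dimethylallyl group.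

Step 14
Reactants: 24 the phenol–alcohol from step 13
Product: 25 (3S)-3-{3,4-bis[(tert-butyldimethylsilyl)oxy]-2-methoxy-5-(2-methylbut-3-en-2-yl)phenyl}-7-[(triisopropylsilyl)oxy]-3,4-dihydro-2H-chromene
Conditions: PPh3, DIAD, THF, 0 °C → rt
Reagents that add atoms: none
Why: Mitsunobu etherification; the only free phenol attacks the activated primary carbon in a 6-exo-tet closure of ring C (O1–C2), and C3 is not a reacting centre so its configuration is kept.

Step 15
Reactants: 25 the silyl-protected isoflavan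
Product: 26 (3S)-3-[3,4-dihydroxy-2-methoxy-5-(2-methylbut-3-en-2-yl)phenyl]-3,4-dihydro-2H-chromen-7-ol
Conditions: Bu4NF, AcOH, THF, 0 °C → rt, Ar
Reagents that add atoms: none
Why: Fluoride desilylation removes all three aryl silyl ethers; buffering with acetic acid under argon keeps the liberated catechol from base-mediated oxidation, and the alkene, the aryl methyl ether and C3 are untouched.

**Compound list**

1 | 2-hydroxy-6-methoxybenzaldehyde | COc1cccc(O)c1C=O | starting material
2 | prenyl bromide (1-bromo-3-methylbut-2-ene) | CC(C)=CCBr | starting material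
3 | 2-methoxy-6-[(3-methylbut-2-en-1-yl)oxy]benzaldehyde | COc1cccc(OCC=C(C)C)c1C=O | intermediate
4 | 2-methoxy-5-(2-methylbut-3-en-2-yl)-6-oxocyclohexa-1,3-diene-1-carbaldehyde (racemic ortho-dienone, not isolated) | O=CC1=C(OC)C=CC(C(C)(C)C=C)C1=O | intermediate
5 | 2-hydroxy-6-methoxy-3-(2-methylbut-3-en-2-yl)benzaldehyde | C=CC(C)(C)c1ccc(OC)c(C=O)c1O | intermediate
6 | 2-hydroxy-6-methoxy-3-(2-methylbut-3-en-2-yl)phenyl formate (not isolated) | C=CC(C)(C)c1ccc(OC)c(OC=O)c1O | intermediate
7 | 3-methoxy-6-(2-methylbut-3-en-2-yl)benzene-1,2-diol | C=CC(C)(C)c1ccc(OC)c(O)c1O | intermediate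
8 | 2,3-bis[(tert-butyldimethylsilyl)oxy]-1-methoxy-4-(2-methylbut-3-en-2-yl)benzene | C=CC(C)(C)c1ccc(OC)c(O[Si](C)(C)C(C)(C)C)c1O[Si](C)(C)C(C)(C)C | intermediate
9 | 1-bromo-3,4-bis[(tert-butyldimethylsilyl)oxy]-2-methoxy-5-(2-methylbut-3-en-2-yl)benzene | C=CC(C)(C)c1cc(Br)c(OC)c(O[Si](C)(C)C(C)(C)C)c1O[Si](C)(C)C(C)(C)C | intermediate
10 | 2,4-dihydroxybenzaldehyde | O=Cc1ccc(O)cc1O | starting material
11 | 2-hydroxy-4-[(triisopropylsilyl)oxy]benzaldehyde | O=Cc1ccc(O[Si](C(C)C)(C(C)C)C(C)C)cc1O | intermediate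
12 | 2-(methoxymethoxy)-4-[(triisopropylsilyl)oxy]benzaldehyde | COCOc1cc(O[Si](C(C)C)(C(C)C)C(C)C)ccc1C=O | intermediate
13 | 2-(methoxymethoxy)-4-[(triisopropylsilyl)oxy]phenyl formate (not isolated) | COCOc1cc(O[Si](C(C)C)(C(C)C)C(C)C)ccc1OC=O | intermediate
14 | 2-(methoxymethoxy)-4-[(triisopropylsilyl)oxy]phenol | COCOc1cc(O[Si](C(C)C)(C(C)C)C(C)C)ccc1O | intermediate
15 | 2-(methoxymethoxy)-4-[(triisopropylsilyl)oxy]phenyl trifluoromethanesulfonate | COCOc1cc(O[Si](C(C)C)(C(C)C)C(C)C)ccc1OS(=O)(=O)C(F)(F)F | intermediate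
16 | vinylboronic acid pinacol ester | C=CB1OC(C)(C)C(C)(C)O1 | starting material
17 | [3,4-bis(tert-butyldimethylsilyloxy)-2-methoxy-5-(2-methylbut-3-en-2-yl)phenyl]lithium (not isolated) | [Li]c1cc(C(C)(C)C=C)c(O[Si](C)(C)C(C)(C)C)c(O[Si](C)(C)C(C)(C)C)c1OC | intermediate
18 | lithium aryl(vinyl)pinacolatoborate from 17 and 16 (not isolated) | [Li+].C=C[B-]1(OC(C)(C)C(C)(C)O1)c1cc(C(C)(C)C=C)c(O[Si](C)(C)C(C)(C)C)c(O[Si](C)(C)C(C)(C)C)c1OC | intermediate
19 | 2-[(1S)-1-{3,4-bis[(tert-butyldimethylsilyl)oxy]-2-methoxy-5-(2-methylbut-3-en-2-yl)phenyl}-2-{2-(methoxymethoxy)-4-[(triisopropylsilyl)oxy]phenyl}ethyl]-4,4,5,5-tetramethyl-1,3,2-dioxaborolane | C=CC(C)(C)c1cc([C@H](Cc2ccc(O[Si](C(C)C)(C(C)C)C(C)C)cc2OCOC)B2OC(C)(C)C(C)(C)O2)c(OC)c(O[Si](C)(C)C(C)(C)C)c1O[Si](C)(C)C(C)(C)C | intermediate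
20 | bromochloromethane | ClCBr | starting material
21 | lithium (S)-configured (chloromethyl)boronate complex of 19 (not isolated) | [Li+].C=CC(C)(C)c1cc([C@H](Cc2ccc(O[Si](C(C)C)(C(C)C)C(C)C)cc2OCOC)[B-]2(CCl)OC(C)(C)C(C)(C)O2)c(OC)c(O[Si](C)(C)C(C)(C)C)c1O[Si](C)(C)C(C)(C)C | intermediate
22 | 2-[(2S)-2-{3,4-bis[(tert-butyldimethylsilyl)oxy]-2-methoxy-5-(2-methylbut-3-en-2-yl)phenyl}-3-{2-(methoxymethoxy)-4-[(triisopropylsilyl)oxy]phenyl}propyl]-4,4,5,5-tetramethyl-1,3,2-dioxaborolane | C=CC(C)(C)c1cc([C@H](Cc2ccc(O[Si](C(C)C)(C(C)C)C(C)C)cc2OCOC)CB2OC(C)(C)C(C)(C)O2)c(OC)c(O[Si](C)(C)C(C)(C)C)c1O[Si](C)(C)C(C)(C)C | intermediate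
23 | (2S)-2-{3,4-bis[(tert-butyldimethylsilyl)oxy]-2-methoxy-5-(2-methylbut-3-en-2-yl)phenyl}-3-{2-(methoxymethoxy)-4-[(triisopropylsilyl)oxy]phenyl}propan-1-ol | C=CC(C)(C)c1cc([C@H](Cc2ccc(O[Si](C(C)C)(C(C)C)C(C)C)cc2OCOC)CO)c(OC)c(O[Si](C)(C)C(C)(C)C)c1O[Si](C)(C)C(C)(C)C | intermediate
24 | 2-[(2S)-2-{3,4-bis[(tert-butyldimethylsilyl)oxy]-2-methoxy-5-(2-methylbut-3-en-2-yl)phenyl}-3-hydroxypropyl]-5-[(triisopropylsilyl)oxy]phenol | C=CC(C)(C)c1cc([C@H](Cc2ccc(O[Si](C(C)C)(C(C)C)C(C)C)cc2O)CO)c(OC)c(O[Si](C)(C)C(C)(C)C)c1O[Si](C)(C)C(C)(C)C | intermediate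
25 | (3S)-3-{3,4-bis[(tert-butyldimethylsilyl)oxy]-2-methoxy-5-(2-methylbut-3-en-2-yl)phenyl}-7-[(triisopropylsilyl)oxy]-3,4-dihydro-2H-chromene | C=CC(C)(C)c1cc([C@H]2COc3cc(O[Si](C(C)C)(C(C)C)C(C)C)ccc3C2)c(OC)c(O[Si](C)(C)C(C)(C)C)c1O[Si](C)(C)C(C)(C)C | intermediate
26 | (3S)-3-[3,4-dihydroxy-2-methoxy-5-(2-methylbut-3-en-2-yl)phenyl]-3,4-dihydro-2H-chromen-7-ol | C=CC(C)(C)c1cc([C@H]2COc3cc(O)ccc3C2)c(OC)c(O)c1O | target

**Step count**

Total: 15 steps. Longest linear sequence: 11 steps (steps 1–5, then 10–15); the ring A branch (steps 6–9) joins at step 10.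

**Steps most likely to fail**

Step 10 (conjunctive coupling). The processes at risk are competition of the palladium-induced 1,2-shift with direct transmetallation, slow oxidative addition of the electron-rich, ortho-substituted triflate, and erosion of enantioface selection by the ortho-methoxy migrating group. The fallback sets out from bromide 9 and aldehyde 12 and comes back at alcohol 23, so steps 11 and 12 are not needed. Aryllithium 17 from 9 (n-BuLi, THF, −78 °C) is opened onto oxirane with BF3·OEt2 to give the ring B arylethanol F1. This is oxidised with TEMPO and PhI(OAc)2 in MeCN/H2O to the arylacetic acid F2, which is coupled (DCC, DMAP) to (4S)-4-benzyl-1,3-oxazolidin-2-one to give the N-acyl oxazolidinone F3. Aldehyde 12 is reduced with NaBH4 to the ring A benzyl alcohol F4 and converted with CBr4 and PPh3 into the benzyl bromide F5. The sodium enolate of F3 (NaN(SiMe3)2, THF, −78 °C) is alkylated by F5 on the face opposite the auxiliary benzyl group (Evans alkylation) to give the (S)-configured alkylated imide F6, and LiBH4 reduction should give 23.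

Step 2 (Claisen rearrangement). The processes at risk are Cope migration of the dienone to the free para carbon (normal prenyl isomer), abnormal Claisen isomerisation and thermal loss of the prenyl group. The fallback sets out from 1 and comes back at bromide 9, so steps 3–5 are replaced; the bromine needed later is put in first and blocks the para position. NBS bromination of 1, expected para to the hydroxyl, gives the bromo salicylaldehyde F7, and O-prenylation with 2 (K2CO3, DMF) gives the prenyl ether F8. Heating in PhNEt2 then leads, through the bromo ortho-dienone F9, to the para-blocked Claisen product F10. Dakin oxidation (H2O2, NaOH) passes through the bromo aryl formate F11 to the bromocatechol F12, and silylation with TBSOTf and 2,6-lutidine gives 9.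

Step 3 (Dakin oxidation). The processes at risk are over-oxidation of the very electron-rich catechol in alkaline peroxide and slow hydroperoxide addition to the doubly ortho-substituted aldehyde. The fallback sets out from 5 and comes back at catechol 7; the catechol is never exposed to alkaline peroxide. The phenol of 5 is capped (NaH, MOMCl, THF) as the MOM-protected aldehyde F13. Baeyer–Villiger oxidation with mCPBA in CH2Cl2 at 0 °C gives the MOM-protected aryl formate F14, which catalytic K2CO3 in MeOH cleaves to the mono-MOM catechol F15. Catalytic HCl in MeOH then removes the MOM group to give 7.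

**Further compounds**

F1 | step 10 | 2-{3,4-bis[(tert-butyldimethylsilyl)oxy]-2-methoxy-5-(2-methylbut-3-en-2-yl)phenyl}ethan-1-ol | C=CC(C)(C)c1cc(CCO)c(OC)c(O[Si](C)(C)C(C)(C)C)c1O[Si](C)(C)C(C)(C)C
F2 | step 10 | {3,4-bis[(tert-butyldimethylsilyl)oxy]-2-methoxy-5-(2-methylbut-3-en-2-yl)phenyl}acetic acid | C=CC(C)(C)c1cc(CC(=O)O)c(OC)c(O[Si](C)(C)C(C)(C)C)c1O[Si](C)(C)C(C)(C)C
F3 | step 10 | (4S)-4-benzyl-3-({3,4-bis[(tert-butyldimethylsilyl)oxy]-2-methoxy-5-(2-methylbut-3-en-2-yl)phenyl}acetyl)-1,3-oxazolidin-2-one | C=CC(C)(C)c1cc(CC(=O)N2[C@@H](Cc3ccccc3)COC2=O)c(OC)c(O[Si](C)(C)C(C)(C)C)c1O[Si](C)(C)C(C)(C)C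
F4 | step 10 | {2-(methoxymethoxy)-4-[(triisopropylsilyl)oxy]phenyl}methanol | OCc1ccc(O[Si](C(C)C)(C(C)C)C(C)C)cc1OCOC
F5 | step 10 | 1-(bromomethyl)-2-(methoxymethoxy)-4-[(triisopropylsilyl)oxy]benzene | BrCc1ccc(O[Si](C(C)C)(C(C)C)C(C)C)cc1OCOC
F6 | step 10 | (4S)-4-benzyl-3-[(2S)-2-{3,4-bis[(tert-butyldimethylsilyl)oxy]-2-methoxy-5-(2-methylbut-3-en-2-yl)phenyl}-3-{2-(methoxymethoxy)-4-[(triisopropylsilyl)oxy]phenyl}propanoyl]-1,3-oxazolidin-2-one | C=CC(C)(C)c1cc([C@H](Cc2ccc(O[Si](C(C)C)(C(C)C)C(C)C)cc2OCOC)C(=O)N2[C@@H](Cc3ccccc3)COC2=O)c(OC)c(O[Si](C)(C)C(C)(C)C)c1O[Si](C)(C)C(C)(C)C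
F7 | step 2 | 3-bromo-6-hydroxy-2-methoxybenzaldehyde | COc1c(Br)ccc(O)c1C=O
F8 | step 2 | 3-bromo-2-methoxy-6-[(3-methylbut-2-en-1-yl)oxy]benzaldehyde | COc1c(Br)ccc(OCC=C(C)C)c1C=O
F9 | step 2 | 3-bromo-2-methoxy-5-(2-methylbut-3-en-2-yl)-6-oxocyclohexa-1,3-diene-1-carbaldehyde (racemic, not isolated) | O=CC1=C(OC)C(Br)=CC(C(C)(C)C=C)C1=O
F10 | step 2 | 3-bromo-6-hydroxy-2-methoxy-5-(2-methylbut-3-en-2-yl)benzaldehyde | C=CC(C)(C)c1cc(Br)c(OC)c(C=O)c1O
F11 | step 2 | 3-bromo-6-hydroxy-2-methoxy-5-(2-methylbut-3-en-2-yl)phenyl formate (not isolated) | C=CC(C)(C)c1cc(Br)c(OC)c(OC=O)c1O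
F12 | step 2 | 4-bromo-3-methoxy-6-(2-methylbut-3-en-2-yl)benzene-1,2-diol | C=CC(C)(C)c1cc(Br)c(OC)c(O)c1O
F13 | step 3 | 6-methoxy-2-(methoxymethoxy)-3-(2-methylbut-3-en-2-yl)benzaldehyde | C=CC(C)(C)c1ccc(OC)c(C=O)c1OCOC
F14 | step 3 | 6-methoxy-2-(methoxymethoxy)-3-(2-methylbut-3-en-2-yl)phenyl formate (not isolated) | C=CC(C)(C)c1ccc(OC)c(OC=O)c1OCOC
F15 | step 3 | 6-methoxy-2-(methoxymethoxy)-3-(2-methylbut-3-en-2-yl)phenol | C=CC(C)(C)c1ccc(OC)c(O)c1OCOC
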